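**Retrosynthetic overview**
The strategy rests on ring A: a 2',4'-dihydroxyphenyl ketone whose C3', C5' and C6' carry only hydrogen. Its carbons C2'–C5' and both phenolic oxygens come from a 1-methoxy-1,3-bis(silyloxy)butadiene (made from methyl acetoacetate), and C1'/C6' are the two sp carbons of a terminal ynone that already bears the enone chain and ring B.
The ynone is cut at the ketone–alkyne bond into an (E)-cinnamic N-methoxy-N-methylamide and ethynylmagnesium bromide. The amide comes from Horner-Wadsworth-Emmons olefination of silyl-protected 5-prenylvanillin.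
5-Prenylvanillin comes from vanillin by O-(1,1-dimethylpropargyl)ation, semihydrogenation and aromatic Claisen rearrangement to C5.
Ring order: ring B is bought as vanillin; ring A is built last by cycloaddition and aromatization, followed only by desilylation.

Key step: step 9

Remark: the double-bond geometries of silyl enol ether 14 and of the ketene acetal in diene 16 are not controlled; both are erased when ring A aromatizes.

**Step 1**
Reactants: 1 vanillin; 2 3-chloro-3-methylbut-1-yne
Product: 3 3-methoxy-4-(2-methylbut-3-yn-2-yloxy)benzaldehyde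
Conditions: K2CO3, KI, CuI (cat.), acetone, reflux
Reagents that add atoms: none
Why: Copper-assisted O-alkylation of the phenoxide with the tertiary propargylic chloride, in which a copper acetylide-derived electrophile lets substitution at the tertiary carbon outrun elimination.

**Step 2**
Reactants: 3 3-methoxy-4-(2-methylbut-3-yn-2-yloxy)benzaldehyde
Product: 4 3-methoxy-4-(2-methylbut-3-en-2-yloxy)benzaldehyde
Conditions: H2 (1 atm), Pd on CaCO3 poisoned with Pb(OAc)2, quinoline, EtOAc, rt, stopped after one equivalent of H2
Reagents that add atoms: none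
Why: Partial hydrogenation on lead-poisoned palladium with quinoline should stop at the alkene and leave the aryl aldehyde and the ether untouched.

**Step 3**
Reactants: 4 3-methoxy-4-(2-methylbut-3-en-2-yloxy)benzaldehyde
Product: 6 4-hydroxy-3-methoxy-5-(3-methylbut-2-en-1-yl)benzaldehyde (5-prenylvanillin), via ortho-dienone 5 (not isolated)
Conditions: N,N-diethylaniline, 140 °C, argon
Reagents that add atoms: none
Why: Aromatic Claisen rearrangement, in which the [3,3]-sigmatropic shift delivers the allyl unit with allylic inversion to C5 (the only ortho carbon bearing hydrogen) and dienone 5 enolizes to the phenol, while the basic solvent suppresses acid-catalysed chroman formation.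

**Step 4**
Reactants: 6 5-prenylvanillin
Product: 7 4-(tert-butyldimethylsilyloxy)-3-methoxy-5-(3-methylbut-2-en-1-yl)benzaldehyde
Conditions: TBSCl, imidazole, DMAP (cat.), DMF, rt
Reagents that add atoms: tert-butyldimethylsilyl chloride, CC(C)(C)[Si](C)(C)Cl
Why: Imidazole-promoted silylation of the phenol, which masks the acidic OH for the olefination and Grignard steps and later keeps the phenol from adding to the neighbouring prenyl group under acid.

**Step 5**
Reactants: 7 silyl-protected 5-prenylvanillin; 8 diethyl [2-(methoxy(methyl)amino)-2-oxoethyl]phosphonate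
Product: 9 (E)-3-[4-(tert-butyldimethylsilyloxy)-3-methoxy-5-(3-methylbut-2-en-1-yl)phenyl]-N-methoxy-N-methylprop-2-enamide
Conditions: 8, NaH (slightly less than 8), THF, 0 °C; then 7, 0 °C to rt
Reagents that add atoms: none
Why: Horner-Wadsworth-Emmons olefination with a stabilized amide phosphonate, which should give the E alkene through the reversible, thermodynamically controlled oxaphosphetane pathway and so sets the only stereogenic element of the target.

**Step 6**
Reactants: 9 (E)-cinnamic N-methoxy-N-methylamide; 10 ethynylmagnesium bromide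
Product: 12 (E)-1-[4-(tert-butyldimethylsilyloxy)-3-methoxy-5-(3-methylbut-2-en-1-yl)phenyl]pent-1-en-4-yn-3-one, via magnesium hemiaminal chelate 11 (not isolated)
Conditions: THF, −20 to 0 °C; inverse quench into cold 1 M aq HCl/Et2O, 0 °C; crude 12 used at once
Reagents that add atoms: none
Why: Weinreb ketone synthesis, in which the alkynyl Grignard adds once to the amide carbonyl to form the stable chelate 11 that collapses to the ketone only on protonation, and the cold acid quench protonates the released N,O-dimethylhydroxylamine before it can add to the ynone.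

**Step 7**
Reactants: 13 methyl acetoacetate
Product: 14 methyl 3-(trimethylsilyloxy)but-2-enoate
Conditions: Me3SiCl, Et3N, hexane, rt
Reagents that add atoms: chlorotrimethylsilane, C[Si](C)(C)Cl
Why: Silyl enol ether formation by O-silylation of the enol form of a beta-keto ester with Me3SiCl and a tertiary amine.

**Step 8**
Reactants: 14 methyl 3-(trimethylsilyloxy)but-2-enoate
Product: 16 1-methoxy-1,3-bis(trimethylsilyloxy)buta-1,3-diene, via lithium dienolate 15 (not isolated)
Conditions: lithium diisopropylamide, THF, −78 °C; Me3SiCl, −78 °C to rt; LiCl filtered off from pentane, diene used crude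
Reagents that add atoms: chlorotrimethylsilane, C[Si](C)(C)Cl
Why: Kinetic gamma-deprotonation of the vinylogous ester gives extended dienolate 15, which is silylated on oxygen to the 1,1,3-trioxygenated diene.

**Step 9**
Reactants: 12 (E)-1-arylpent-1-en-4-yn-3-one; 16 1-methoxy-1,3-bis(trimethylsilyloxy)buta-1,3-diene
Product: 18 (E)-3-[4-(tert-butyldimethylsilyloxy)-3-methoxy-5-(3-methylbut-2-en-1-yl)phenyl]-1-(2,4-dihydroxyphenyl)prop-2-en-1-one, via cyclohexa-1,4-diene cycloadduct 17 (not isolated)
Conditions: 16 (1.5 equiv), toluene, −20 °C to rt; then 1 M aq HCl, THF, 0 °C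
Reagents that add atoms: none
Why: Diene 16 has its largest HOMO coefficient at the unsubstituted CH2 terminus, which bonds to the terminal alkyne carbon of ynone 12 (C5'–C6') while the ketene acetal carbon bonds to the acyl-bearing alkyne carbon (C2'–C1'); this is a strongly asynchronous normal-demand Diels-Alder reaction whose stepwise extreme (Mukaiyama-Michael addition, then attack of the allenolate carbon on the ketene acetal carbon) gives the same adduct 17. The closest known chemistry is the cycloaddition of 1-alkoxy-1,3-bis(silyloxy)butadienes and related 1,1,3-trioxygenated dienes with acetylenic esters and ketones, which gives 2,4-dioxygenated aryl carbonyl compounds after loss of alcohol. Ring A, the only ring formed, closes as a six-membered carbocycle in the intermolecular (4+2) event (a 6-exo-trig closure in the stepwise picture); dilute acid then cleaves the mixed methyl silyl ketal at C2', methanol is expelled, the dienone enolizes to the arene and the C4' silyl ether is hydrolyzed. No stereocenter survives, since the racemic ketal carbon of 17 is flattened on aromatization and the E alkene is not touched. Regioselectivity (acyl ortho to one oxygen and para to the other) should follow from the matched polarization of diene and ynone, and chemoselectivity for the alkyne over the enone from the unhindered, more electrophilic terminal alkyne carbon against a beta-aryl enone carbon deactivated by the electron-rich ring B. Leaving out any Lewis acid should keep diene C2 from attacking the ketone carbonyl (the formal 3+3 salicylate pathway) and spare the prenyl group and the aryl silyl ether.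

**Step 10**
Reactants: 18 abyssinone D tert-butyldimethylsilyl ether
Product: 19 abyssinone D, (E)-1-(2,4-dihydroxyphenyl)-3-[4-hydroxy-3-methoxy-5-(3-methylbut-2-en-1-yl)phenyl]prop-2-en-1-one
Conditions: Bu4NF, AcOH (1:1), THF, 0 °C
Reagents that add atoms: none
Why: Fluoride-mediated cleavage of the aryl silyl ether, with acetic acid buffering the phenoxides so that the 2'-hydroxychalcone should not close to the flavanone by oxa-Michael addition.

**Compound list**
1 | vanillin (4-hydroxy-3-methoxybenzaldehyde) | COc1cc(C=O)ccc1O | starting material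
2 | 3-chloro-3-methylbut-1-yne | CC(C)(Cl)C#C | starting material
3 | 3-methoxy-4-(2-methylbut-3-yn-2-yloxy)benzaldehyde | COc1cc(C=O)ccc1OC(C)(C)C#C | intermediate
4 | 3-methoxy-4-(2-methylbut-3-en-2-yloxy)benzaldehyde | COc1cc(C=O)ccc1OC(C)(C)C=C | intermediate
5 | 5-methoxy-3-(3-methylbut-2-en-1-yl)-4-oxocyclohexa-1,5-diene-1-carbaldehyde (ortho-dienone, racemic, not isolated) | COC1=CC(C=O)=CC(CC=C(C)C)C1=O | intermediate
6 | 4-hydroxy-3-methoxy-5-(3-methylbut-2-en-1-yl)benzaldehyde (5-prenylvanillin) | COc1cc(C=O)cc(CC=C(C)C)c1O | intermediate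
7 | 4-(tert-butyldimethylsilyloxy)-3-methoxy-5-(3-methylbut-2-en-1-yl)benzaldehyde | COc1cc(C=O)cc(CC=C(C)C)c1O[Si](C)(C)C(C)(C)C | intermediate
8 | diethyl [2-(methoxy(methyl)amino)-2-oxoethyl]phosphonate | CCOP(=O)(CC(=O)N(C)OC)OCC | starting material
9 | (E)-3-[4-(tert-butyldimethylsilyloxy)-3-methoxy-5-(3-methylbut-2-en-1-yl)phenyl]-N-methoxy-N-methylprop-2-enamide | COc1cc(/C=C/C(=O)N(C)OC)cc(CC=C(C)C)c1O[Si](C)(C)C(C)(C)C | intermediate
10 | ethynylmagnesium bromide | C#C[Mg]Br | starting material
11 | bromomagnesium alkoxide of the tetrahedral adduct of 9 and 10 (chelate, racemic, not isolated) | COc1cc(/C=C/C(O[Mg]Br)(C#C)N(C)OC)cc(CC=C(C)C)c1O[Si](C)(C)C(C)(C)C | intermediate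
12 | (E)-1-[4-(tert-butyldimethylsilyloxy)-3-methoxy-5-(3-methylbut-2-en-1-yl)phenyl]pent-1-en-4-yn-3-one | COc1cc(/C=C/C(=O)C#C)cc(CC=C(C)C)c1O[Si](C)(C)C(C)(C)C | intermediate
13 | methyl acetoacetate | COC(=O)CC(C)=O | starting material
14 | methyl 3-(trimethylsilyloxy)but-2-enoate (geometry not controlled) | COC(=O)C=C(C)O[Si](C)(C)C | intermediate
15 | lithium dienolate of 14 (not isolated) | [Li]OC(OC)=CC(=C)O[Si](C)(C)C | intermediate
16 | 1-methoxy-1,3-bis(trimethylsilyloxy)buta-1,3-diene (geometry not controlled) | COC(O[Si](C)(C)C)=CC(=C)O[Si](C)(C)C | intermediate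
17 | (E)-3-[4-(tert-butyldimethylsilyloxy)-3-methoxy-5-(3-methylbut-2-en-1-yl)phenyl]-1-[6-methoxy-4,6-bis(trimethylsilyloxy)cyclohexa-1,4-dien-1-yl]prop-2-en-1-one (racemic, not isolated) | COc1cc(/C=C/C(=O)C2=CCC(O[Si](C)(C)C)=CC2(OC)O[Si](C)(C)C)cc(CC=C(C)C)c1O[Si](C)(C)C(C)(C)C | intermediate
18 | (E)-3-[4-(tert-butyldimethylsilyloxy)-3-methoxy-5-(3-methylbut-2-en-1-yl)phenyl]-1-(2,4-dihydroxyphenyl)prop-2-en-1-one | COc1cc(/C=C/C(=O)c2ccc(O)cc2O)cc(CC=C(C)C)c1O[Si](C)(C)C(C)(C)C | intermediate
19 | abyssinone D | COc1cc(/C=C/C(=O)c2ccc(O)cc2O)cc(CC=C(C)C)c1O | target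

**Step count**
Total: 10 steps. Longest linear sequence: 8 steps (steps 1, 2, 3, 4, 5, 6, 9, 10 from vanillin); the diene arm (steps 7 and 8) joins at step 9.

**Steps most likely to fail**

Step 9. Aromatization could proceed with loss of silanol in place of methanol and leave ring A O-methylated. The Michael addition could also stall before ring closure, or the terminal ynone could oligomerize faster than it is trapped. The fallback sets out from amide 9 and comes back to the route at 18, bringing ring A in preformed. Commercial 4-bromoresorcinol F1 would be protected (MOMCl, i-Pr2NEt, CH2Cl2) as 1-bromo-2,4-bis(methoxymethoxy)benzene F2. Bromine-lithium exchange (n-butyllithium, THF, −78 °C) would give [2,4-bis(methoxymethoxy)phenyl]lithium F3, which should acylate 9 to (E)-1-[2,4-bis(methoxymethoxy)phenyl]-3-[4-(tert-butyldimethylsilyloxy)-3-methoxy-5-(3-methylbut-2-en-1-yl)phenyl]prop-2-en-1-one F4. Mild acidic methanolysis (HCl, MeOH, rt) should remove both acetals and return 18; the silyl ether keeps the ring B phenol from closing onto the prenyl group.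

Step 6. The liberated N,O-dimethylhydroxylamine could add in conjugate fashion to the ynone during the quench, and the terminal enynone could oligomerize on concentration. The fallback sets out from 9 and comes back at 12, removing the amine before any ynone exists. Reduction with diisobutylaluminium hydride (i-Bu2AlH, THF, −78 °C) would give (E)-3-[4-(tert-butyldimethylsilyloxy)-3-methoxy-5-(3-methylbut-2-en-1-yl)phenyl]prop-2-enal F5. Addition of ethynylmagnesium bromide 10 (THF, −78 °C) should give racemic (E)-1-[4-(tert-butyldimethylsilyloxy)-3-methoxy-5-(3-methylbut-2-en-1-yl)phenyl]pent-1-en-4-yn-3-ol F6. Oxidation of this doubly activated alcohol with MnO2 in CH2Cl2 at rt should deliver 12.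

Step 3. Ionization or elimination of the tertiary allylic ether (loss of the five-carbon unit, returning vanillin) could compete with the sigmatropic shift, and the ortho-prenylphenol could cyclize to a chroman at high temperature. The fallback sets out from vanillin 1 and comes back at 6. O-Allylation (allyl bromide, K2CO3, acetone, reflux) would give 4-(allyloxy)-3-methoxybenzaldehyde F7. Claisen rearrangement of this robust primary allyl ether (N,N-diethylaniline, 200 °C) should give 5-allylvanillin F8. Cross-metathesis with excess 2-methylbut-2-ene (second-generation Grubbs catalyst, (H2IMes)(PCy3)Cl2Ru=CHPh, CH2Cl2, 40 °C) should convert the allyl group into the prenyl group of 6.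

**Further compounds**
F1 | step 9 | 4-bromoresorcinol | Oc1ccc(Br)c(O)c1
F2 | step 9 | 1-bromo-2,4-bis(methoxymethoxy)benzene | COCOc1ccc(Br)c(OCOC)c1
F3 | step 9 | [2,4-bis(methoxymethoxy)phenyl]lithium | [Li]c1ccc(OCOC)cc1OCOC
F4 | step 9 | (E)-1-[2,4-bis(methoxymethoxy)phenyl]-3-[4-(tert-butyldimethylsilyloxy)-3-methoxy-5-(3-methylbut-2-en-1-yl)phenyl]prop-2-en-1-one | COCOc1ccc(C(=O)/C=C/c2cc(OC)c(O[Si](C)(C)C(C)(C)C)c(CC=C(C)C)c2)c(OCOC)c1
F5 | step 6 | (E)-3-[4-(tert-butyldimethylsilyloxy)-3-methoxy-5-(3-methylbut-2-en-1-yl)phenyl]prop-2-enal | COc1cc(/C=C/C=O)cc(CC=C(C)C)c1O[Si](C)(C)C(C)(C)C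
F6 | step 6 | (E)-1-[4-(tert-butyldimethylsilyloxy)-3-methoxy-5-(3-methylbut-2-en-1-yl)phenyl]pent-1-en-4-yn-3-ol (racemic) | COc1cc(/C=C/C(O)C#C)cc(CC=C(C)C)c1O[Si](C)(C)C(C)(C)C
F7 | step 3 | 4-(allyloxy)-3-methoxybenzaldehyde | C=CCOc1ccc(C=O)cc1OC
F8 | step 3 | 5-allylvanillin (4-hydroxy-3-methoxy-5-(prop-2-en-1-yl)benzaldehyde) | C=CCc1cc(C=O)cc(OC)c1O
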